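**Retrosynthetic overview**
1. The target is PGE3 1,15‑lactone 11‑acetate; the acetate comes last, from the 11‑O‑TBS macrolactone 19.
2. The 13‑membered ring is closed at C6–C7 by a Rh‑catalysed intramolecular conjugate addition of a (Z)‑alkenylboronate to the α‑methylene cyclopentanone 18, which also sets C8.
3. 18 comes from a C12–C13 union: Cu‑catalysed SN2′ coupling of an (E)‑alkenylzirconocene (from ester 16) with the Morita–Baylis–Hillman acetate 5, which sets C12.
4. 16 is the ester of propargylic alcohol 11 (C15 set by asymmetric transfer hydrogenation) with the (Z)‑boryl acid 15; 5 comes from (R)‑4‑hydroxycyclopentenone and formaldehyde.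
5. Ring order: the cyclopentane ring is bought in with 1; the macrolactone ring is formed in step 12.

Assumption: the target is the (5Z,8R,11R,12R,13E,15S,17Z) isomer encoded by the SMILES, and 8 is bought as its commercial 0.5 M THF solution.

**Route**

Step 1
Reactants: 1 (R)-4-hydroxycyclopent-2-en-1-one
Product: 2 (R)-4-[(tert-butyldimethylsilyl)oxy]cyclopent-2-en-1-one
Conditions: TBSCl, imidazole, CH2Cl2, 0 °C to rt
Reagents that add atoms: tert-butyldimethylsilyl chloride, CC(C)(C)[Si](C)(C)Cl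
Why: Imidazole-promoted silyl ether formation protects the C11 hydroxyl, whose (R) configuration is bought in with 1 and is not touched.

Step 2
Reactants: 2 (R)-4-[(tert-butyldimethylsilyl)oxy]cyclopent-2-en-1-one; 3 formaldehyde (37% aqueous)
Product: 4 (R)-4-[(tert-butyldimethylsilyl)oxy]-2-(hydroxymethyl)cyclopent-2-en-1-one
Conditions: imidazole (0.3 equiv), THF/H2O 1:1, rt
Reagents that add atoms: none
Why: Morita–Baylis–Hillman reaction, in which reversible conjugate addition of imidazole gives an enolate that adds to formaldehyde and then expels the catalyst; no stereocentre is formed and the weak base leaves C11 intact.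

Step 3
Reactants: 4 (R)-4-[(tert-butyldimethylsilyl)oxy]-2-(hydroxymethyl)cyclopent-2-en-1-one
Product: 5 [(3R)-3-[(tert-butyldimethylsilyl)oxy]-5-oxocyclopent-1-en-1-yl]methyl acetate
Conditions: Ac2O, pyridine, DMAP (cat.), CH2Cl2, 0 °C
Reagents that add atoms: acetic anhydride, CC(=O)OC(C)=O
Why: Standard acetylation of the primary alcohol turns the Baylis–Hillman adduct into an SN2′ electrophile.

Step 4
Reactants: 6 (3Z)-hex-3-enoic acid
Product: 7 (3Z)-N-methoxy-N-methylhex-3-enamide
Conditions: MeNH(OMe)·HCl, EDC·HCl, N-methylmorpholine, CH2Cl2, 0 °C to rt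
Reagents that add atoms: N,O-dimethylhydroxylamine hydrochloride, CNOC.Cl
Why: Carbodiimide amidation to the Weinreb amide runs near neutrality, so the β,γ-(Z)-alkene does not move into conjugation.

Step 5
Reactants: 7 (3Z)-N-methoxy-N-methylhex-3-enamide; 8 lithium (trimethylsilyl)acetylide
Product: 9 (5Z)-1-(trimethylsilyl)oct-5-en-1-yn-3-one
Conditions: THF, −78 to −40 °C; cold sat. NH4Cl quench
Reagents that add atoms: none
Why: Weinreb ketone synthesis, where the chelated tetrahedral intermediate prevents over-addition and masks the acidic C16 methylene until the cold quench.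

Step 6
Reactants: 9 (5Z)-1-(trimethylsilyl)oct-5-en-1-yn-3-one
Product: 10 (3S,5Z)-1-(trimethylsilyl)oct-5-en-1-yn-3-ol
Conditions: Ru[(S,S)-TsDPEN](p-cymene) (preformed amido complex, 2 mol%), i-PrOH, rt
Reagents that add atoms: none
Why: Noyori asymmetric transfer hydrogenation of an alkynyl ketone, in which the (S,S) catalyst delivers hydride to the face that gives the (S) propargylic alcohol (C15) and the base-free medium keeps the skipped enyne in place.

Step 7
Reactants: 10 (3S,5Z)-1-(trimethylsilyl)oct-5-en-1-yn-3-ol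
Product: 11 (3S,5Z)-oct-5-en-1-yn-3-ol
Conditions: K2CO3 (0.2 equiv), MeOH, 0 °C to rt
Reagents that add atoms: none
Why: Methoxide-mediated protodesilylation of the alkynylsilane frees the terminal alkyne without affecting C15 or the (Z)-alkene.

Step 8
Reactants: 12 hex-5-ynoic acid
Product: 13 tert-butyldimethylsilyl hex-5-ynoate
Conditions: TBSCl, imidazole, CH2Cl2, 0 °C to rt (used without chromatography)
Reagents that add atoms: tert-butyldimethylsilyl chloride, CC(C)(C)[Si](C)(C)Cl
Why: Silyl ester formation masks the acidic proton that would otherwise consume pinacolborane in the next step.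

Step 9
Reactants: 13 tert-butyldimethylsilyl hex-5-ynoate
Product: 15 (5Z)-6-(4,4,5,5-tetramethyl-1,3,2-dioxaborolan-2-yl)hex-5-enoic acid, via silyl ester boronate 14 (not isolated)
Conditions: HBpin (1.0 equiv), 13 (1.3 equiv), [Rh(cod)Cl]2 (1.5 mol%), P(i-Pr)3 (6 mol%), Et3N (1 equiv), cyclohexane, rt; then AcOH/THF/H2O 3:1:1, rt
Reagents that add atoms: pinacolborane, CC1(C)OBOC1(C)C
Why: Miyaura rhodium-catalysed trans-hydroboration of a terminal alkyne (via a rhodium vinylidene) gives the (Z)-alkenylboronate, and mild aqueous acid then cleaves the labile silyl ester.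

Step 10
Reactants: 11 (3S,5Z)-oct-5-en-1-yn-3-ol; 15 (5Z)-6-(4,4,5,5-tetramethyl-1,3,2-dioxaborolan-2-yl)hex-5-enoic acid
Product: 16 (3S,5Z)-oct-5-en-1-yn-3-yl (5Z)-6-(4,4,5,5-tetramethyl-1,3,2-dioxaborolan-2-yl)hex-5-enoate
Conditions: DCC, DMAP (0.1 equiv), CH2Cl2, 0 °C to rt
Reagents that add atoms: none
Why: Steglich esterification acylates the C15 oxygen with retention and installs the future lactone linkage while the pinacolboronate is inert.

Step 11
Reactants: 16 (3S,5Z)-oct-5-en-1-yn-3-yl (5Z)-6-(pinacolboryl)hex-5-enoate; 5 [(3R)-3-[(tert-butyldimethylsilyl)oxy]-5-oxocyclopent-1-en-1-yl]methyl acetate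
Product: 18 (1E,3S,5Z)-1-[(1R,5R)-5-[(tert-butyldimethylsilyl)oxy]-2-methylidene-3-oxocyclopentyl]octa-1,5-dien-3-yl (5Z)-6-(pinacolboryl)hex-5-enoate, via alkenylzirconocene chloride 17 (not isolated)
Conditions: Cp2Zr(H)Cl (1.05 equiv), CH2Cl2, 0 °C to rt, 20 min; then added slowly to 5 (1.3 equiv), CuBr·SMe2 (10 mol%), THF, −20 to 0 °C
Reagents that add atoms: none
Why: Schwartz hydrozirconation (syn, terminal-selective) gives the (E)-alkenylzirconocene, and copper-catalysed SN2′ substitution of the Baylis–Hillman acetate (conjugate addition then β-acetoxy elimination) forms C12–C13 anti to the silyloxy group, setting C12 (R) and unveiling the exocyclic enone.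

Step 12
Reactants: 18 (1E,3S,5Z)-1-[(1R,5R)-5-[(tert-butyldimethylsilyl)oxy]-2-methylidene-3-oxocyclopentyl]octa-1,5-dien-3-yl (5Z)-6-(pinacolboryl)hex-5-enoate
Product: 19 (5Z,8R,11R,12R,13E,15S,17Z)-11-[(tert-butyldimethylsilyl)oxy]-9-oxoprosta-5,13,17-trien-1,15-olide (PGE3 1,15-lactone 11-TBS ether)
Conditions: [Rh(OH)(cod)]2 (5 mol%), 1,4-dioxane/H2O 10:1, 40 °C, syringe-pump addition of 18 over 12 h to 1 mM
Reagents that add atoms: none
Why: Proposed new method: a rhodium(I)-catalysed intramolecular 1,4-addition of a (Z)-alkenyl pinacolboronate to an exocyclic α-methylene ketone used as a 13-membered macrocyclisation, in which B-to-Rh transmetalation at Rh–OH gives the (Z)-alkenylrhodium with retention, the ester tether holds it over the unhindered s-cis-locked C8=CH2 acceptor, syn-carborhodation forms C6–C7 and the oxa-π-allyl rhodium is protonated by water (regenerating Rh–OH) to set C8, which should settle as 8R (trans to the C12 chain) because this α-centre equilibrates to the more stable trans-2,3-disubstituted cyclopentanone (brief KOAc/EtOH equilibration if an 8-epimer persists), while high dilution suppresses oligomers; the closest known reaction type is the intermolecular Hayashi–Miyaura conjugate addition of alkenylboron reagents to enones, which has not been used to close a macrocycle.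

Step 13
Reactants: 19 PGE3 1,15-lactone 11-TBS ether
Product: 20 (5Z,8R,11R,12R,13E,15S,17Z)-11-hydroxy-9-oxoprosta-5,13,17-trien-1,15-olide (PGE3 1,15-lactone)
Conditions: 48% aq. HF, MeCN, 0 °C
Reagents that add atoms: none
Why: Acidic fluoride desilylation removes the TBS ether without the base-induced β-elimination of the β-hydroxy ketone and without opening the lactone.

Step 14
Reactants: 20 PGE3 1,15-lactone
Product: 21 (5Z,8R,11R,12R,13E,15S,17Z)-11-acetoxy-9-oxoprosta-5,13,17-trien-1,15-olide (PGE3 1,15-lactone 11-acetate, target)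
Conditions: Ac2O, pyridine, CH2Cl2, 0 °C, short reaction time
Reagents that add atoms: acetic anhydride, CC(=O)OC(C)=O
Why: Acetylation of the only free hydroxyl with retention at C11 gives the target, with cold pyridine keeping elimination to the PGA-type enone slow.

**Compound list**
1 | (R)-4-hydroxycyclopent-2-en-1-one | O=C1C=C[C@H](O)C1 | starting material
2 | (R)-4-[(tert-butyldimethylsilyl)oxy]cyclopent-2-en-1-one | O=C1C=C[C@H](O[Si](C)(C)C(C)(C)C)C1 | intermediate
3 | formaldehyde | C=O | starting material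
4 | (R)-4-[(tert-butyldimethylsilyl)oxy]-2-(hydroxymethyl)cyclopent-2-en-1-one | O=C1C(CO)=C[C@H](O[Si](C)(C)C(C)(C)C)C1 | intermediate
5 | [(3R)-3-[(tert-butyldimethylsilyl)oxy]-5-oxocyclopent-1-en-1-yl]methyl acetate | CC(=O)OCC1=C[C@H](O[Si](C)(C)C(C)(C)C)CC1=O | intermediate
6 | (3Z)-hex-3-enoic acid | CC/C=C\CC(=O)O | starting material
7 | (3Z)-N-methoxy-N-methylhex-3-enamide | CC/C=C\CC(=O)N(C)OC | intermediate
8 | lithium (trimethylsilyl)acetylide | [Li]C#C[Si](C)(C)C | starting material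
9 | (5Z)-1-(trimethylsilyl)oct-5-en-1-yn-3-one | CC/C=C\CC(=O)C#C[Si](C)(C)C | intermediate
10 | (3S,5Z)-1-(trimethylsilyl)oct-5-en-1-yn-3-ol | CC/C=C\C[C@H](O)C#C[Si](C)(C)C | intermediate
11 | (3S,5Z)-oct-5-en-1-yn-3-ol | CC/C=C\C[C@H](O)C#C | intermediate
12 | hex-5-ynoic acid | C#CCCCC(=O)O | starting material
13 | tert-butyldimethylsilyl hex-5-ynoate | C#CCCCC(=O)O[Si](C)(C)C(C)(C)C | intermediate
14 | tert-butyldimethylsilyl (5Z)-6-(4,4,5,5-tetramethyl-1,3,2-dioxaborolan-2-yl)hex-5-enoate | CC(C)(C)[Si](C)(C)OC(=O)CCC/C=C\B1OC(C)(C)C(C)(C)O1 | intermediate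
15 | (5Z)-6-(4,4,5,5-tetramethyl-1,3,2-dioxaborolan-2-yl)hex-5-enoic acid | OC(=O)CCC/C=C\B1OC(C)(C)C(C)(C)O1 | intermediate
16 | (3S,5Z)-oct-5-en-1-yn-3-yl (5Z)-6-(4,4,5,5-tetramethyl-1,3,2-dioxaborolan-2-yl)hex-5-enoate | CC/C=C\C[C@H](OC(=O)CCC/C=C\B1OC(C)(C)C(C)(C)O1)C#C | intermediate
17 | chlorobis(cyclopentadienyl)[(1E,3S,5Z)-3-{[(5Z)-6-(pinacolboryl)hex-5-enoyl]oxy}octa-1,5-dien-1-yl]zirconium | CC/C=C\C[C@H](OC(=O)CCC/C=C\B1OC(C)(C)C(C)(C)O1)/C=C/[Zr](Cl)(C2C=CC=C2)C2C=CC=C2 | intermediate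
18 | (1E,3S,5Z)-1-[(1R,5R)-5-[(tert-butyldimethylsilyl)oxy]-2-methylidene-3-oxocyclopentyl]octa-1,5-dien-3-yl (5Z)-6-(pinacolboryl)hex-5-enoate (dienyl chain trans to OTBS) | CC/C=C\C[C@H](OC(=O)CCC/C=C\B1OC(C)(C)C(C)(C)O1)/C=C/[C@H]2[C@H](O[Si](C)(C)C(C)(C)C)CC(=O)C2=C | intermediate
19 | (5Z,8R,11R,12R,13E,15S,17Z)-11-[(tert-butyldimethylsilyl)oxy]-9-oxoprosta-5,13,17-trien-1,15-olide | CC/C=C\C[C@H]1/C=C/[C@H]2[C@H](O[Si](C)(C)C(C)(C)C)CC(=O)[C@@H]2C/C=C\CCCC(=O)O1 | intermediate
20 | (5Z,8R,11R,12R,13E,15S,17Z)-11-hydroxy-9-oxoprosta-5,13,17-trien-1,15-olide | CC/C=C\C[C@H]1/C=C/[C@H]2[C@H](O)CC(=O)[C@@H]2C/C=C\CCCC(=O)O1 | intermediate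
21 | (5Z,8R,11R,12R,13E,15S,17Z)-11-acetoxy-9-oxoprosta-5,13,17-trien-1,15-olide | CC/C=C\C[C@H]1/C=C/[C@H]2[C@H](OC(C)=O)CC(=O)[C@@H]2C/C=C\CCCC(=O)O1 | target

**Step count**
Total steps: 14. Longest linear sequence: 9 (steps 4, 5, 6, 7, 10, 11, 12, 13, 14, from acid 6), which is 64% of the total.

**Three steps most likely to fail**

Step 12 (the proposed macrocyclisation) may give protodeboronated open-chain ester, oligomers or the 8-epimer. The fallback closes the ring by lactonisation with known chemistry; it sets out from 11 (with 5 and 15) and comes back at 19. Alcohol 11 is silylated (TESCl, imidazole) to (3S,5Z)-3-[(triethylsilyl)oxy]oct-5-en-1-yne F1. Hydrozirconation gives the alkenylzirconocene chloride F2, which is coupled with 5 under the step 11 conditions to the 15-O-TES α-methylene ketone F3. Intermolecular Rh-catalysed Hayashi–Miyaura addition of acid 15 ([Rh(OH)(cod)]2, dioxane/H2O, KHCO3) gives 11-O-TBS-15-O-TES-PGE3 F4. AcOH/THF/H2O removes the TES group to give 11-O-TBS-PGE3 F5. Corey–Nicolaou activation (2,2′-dipyridyl disulfide, PPh3) gives the S-(pyridin-2-yl) thioester F6, which lactonises in refluxing xylene at high dilution to 19.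

Step 11 (the union) may suffer a second conjugate addition of 17 to the product enone 18, or side reactions of the polyfunctional zirconocene. The fallback separates C–C bond formation from methylene formation; it sets out from 16 (via 17) and enone 2 and comes back at 18. Rh-catalysed conjugate addition of 17 to 2 ([RhCl(cod)]2, THF) gives the zirconium enolate F7. Monomeric formaldehyde traps it as the 8-hydroxymethyl ketone F8 (hydroxymethyl trans to the C12 chain). MsCl/Et3N then dehydrates F8 to 18.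

Step 9 (trans-hydroboration) may give Z/E mixtures or lose the silyl ester early. The fallback builds the (Z)-alkene by reduction and borylates afterwards; it sets out from 12 and comes back at 15. Iodination (I2, KOH, MeOH; then acidify) gives 6-iodohex-5-ynoic acid F9. Diimide reduction (2-nitrobenzenesulfonylhydrazide, Et3N) gives (5Z)-6-iodohex-5-enoic acid F10. Stereoretentive Miyaura borylation (B2pin2, PdCl2(PPh3)2, KOPh, toluene, 50 °C; then acidify) gives 15.

**Further compounds**
F1 | step 12 | (3S,5Z)-3-[(triethylsilyl)oxy]oct-5-en-1-yne | CC/C=C\C[C@H](O[Si](CC)(CC)CC)C#C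
F2 | step 12 | chlorobis(cyclopentadienyl)[(1E,3S,5Z)-3-[(triethylsilyl)oxy]octa-1,5-dien-1-yl]zirconium | CC/C=C\C[C@H](O[Si](CC)(CC)CC)/C=C/[Zr](Cl)(C1C=CC=C1)C1C=CC=C1
F3 | step 12 | (4R,5R)-4-[(tert-butyldimethylsilyl)oxy]-2-methylidene-5-[(1E,3S,5Z)-3-[(triethylsilyl)oxy]octa-1,5-dien-1-yl]cyclopentan-1-one | CC/C=C\C[C@H](O[Si](CC)(CC)CC)/C=C/[C@H]1[C@H](O[Si](C)(C)C(C)(C)C)CC(=O)C1=C
F4 | step 12 | 11-O-TBS-15-O-TES-PGE3 (free acid) | CC/C=C\C[C@H](O[Si](CC)(CC)CC)/C=C/[C@H]1[C@H](O[Si](C)(C)C(C)(C)C)CC(=O)[C@@H]1C/C=C\CCCC(=O)O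
F5 | step 12 | 11-O-TBS-PGE3 (free acid, 15-OH) | CC/C=C\C[C@H](O)/C=C/[C@H]1[C@H](O[Si](C)(C)C(C)(C)C)CC(=O)[C@@H]1C/C=C\CCCC(=O)O
F6 | step 12 | 11-O-TBS-PGE3 S-(pyridin-2-yl) thioester | CC/C=C\C[C@H](O)/C=C/[C@H]1[C@H](O[Si](C)(C)C(C)(C)C)CC(=O)[C@@H]1C/C=C\CCCC(=O)Sc1ccccn1
F7 | step 11 | zirconium enolate of the conjugate adduct of 17 and 2 | CC/C=C\C[C@H](OC(=O)CCC/C=C\B1OC(C)(C)C(C)(C)O1)/C=C/[C@H]2[C@H](O[Si](C)(C)C(C)(C)C)CC(O[Zr](Cl)(C3C=CC=C3)C3C=CC=C3)=C2
F8 | step 11 | 8-(hydroxymethyl) ketone (hydroxymethyl trans to the C12 chain, OTBS trans to the C12 chain) | CC/C=C\C[C@H](OC(=O)CCC/C=C\B1OC(C)(C)C(C)(C)O1)/C=C/[C@H]2[C@H](O[Si](C)(C)C(C)(C)C)CC(=O)[C@@H]2CO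
F9 | step 9 | 6-iodohex-5-ynoic acid | OC(=O)CCCC#CI
F10 | step 9 | (5Z)-6-iodohex-5-enoic acid | OC(=O)CCC/C=C\I
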